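## The problem

The target 22 is a flavone whose A ring is substituted at every position except C8. It carries a methoxy group at C5, a free hydroxyl at C7 and, between them at C6, an N-methylpiperidine joined through C2'. C2' is the only stereocentre and is (S); no neighbouring centre can relay to it, so its configuration must come from a catalyst, an auxiliary or the chiral pool. The centre is benzylic, α to nitrogen and attached to a 1,3,5-trioxygenated ring. Ionisation of the C2'–N bond towards a quinone-methide-like cation is therefore the way hot acid, or a free ortho/para phenol under forcing conditions, could racemise it. Regiochemistry is the second problem: the pyranone must be fused with O1 para to C6, and the two oxygens flanking C6, equivalent until the pyranone exists, must end as one methyl ether and one phenol. The tertiary amine (quaternisation) and the chromone (hydride reagents) fix the order of events: all lactam- and carboxyl-level work on the piperidine must be finished before the pyranone is built. The enabling feature is that C2', N1', C6' and C5' form a 2-azadiene, aryl–CH=N–C(OSi)=CH2, once C6' is at the lactam oxidation level. C3'–C4' is then a two-carbon dienophile, and the formyl carbon of a benzaldehyde becomes C2' in a cycloaddition that a chiral Lewis acid can make enantioselective.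

## Retrosynthesis

**O7–CH3.** The last bond cut is the 7-O-methyl bond, leading back to the 5,7-dimethoxyflavone 21. Keeping both flanking oxygens as methyl ethers makes the aryl group symmetric about the aryl–C2' axis throughout the piperidine construction, so later acylation can give only one regioisomer. Two different ethers would make the two free ring positions inequivalent and demand a regioselective acylation that nothing controls. The price is one selective demethylation. In 21 the 7-methoxy group is para to the C4 carbonyl (a vinylogous ester), and a soft nucleophile should dealkylate it in preference to the 5-methoxy group, whose phenoxide would lie peri to the carbonyl oxygen.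

**O1–C2 and C4a–C4.** The pyranone of 21 is opened at O1–C2 to the ortho-hydroxyaryl ynone 20, the deprotected form of ynone 19. Ynone 19 is cut at the aryl–carbonyl bond into aryllithium 18, generated from arylpiperidine 15, and Weinreb amide 17, made in one step from 3-phenylpropiolic acid 16. This removes nine carbons and the heterocycle in two operations. Compared with phenol release, Friedel–Crafts acetylation, Baker–Venkataraman transfer and cyclodehydration, it saves two steps and avoids a hot Lewis acid on a free phenol carrying the benzylic amine. It also dictates the protecting group. The para oxygen of 15 is a methoxymethyl ether, which with the adjacent methoxy group directs lithiation to the only free ring positions (equivalent by rotation) and is the future O1. The forward steps must metalate the ring and not C2'–H, add once to the amide, and close 6-endo.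

**N–CH3 and C6'=O.** Amine 15 is traced to N-methyl lactam 14 and then to secondary lactam 13. Methylating at the lactam stage excludes over-alkylation, and a tertiary lactam is reduced cleanly by hydride. Both operations precede the chromone, which would not tolerate the hydride.

**C3'–CO2H.** Lactam 13 is given back a carboxyl at C3' (acid 11), which is the hydrolysis product of imide 9. The carboxyl is the trace of the dienophile's activating group. Its radical removal deletes the C3' stereocentre, so only C2' has to be right in absolute terms.

**C2'–C3' and C4'–C5' (key cut).** Imide 9 is divided into 2-azadiene 6 and 3-acryloyl-1,3-oxazolidin-2-one 7. Against a cut at N1'–C2' (cyclisation onto a benzylic cation) or at aryl–C2' (addition of a di-ortho-substituted aryl metal to a cyclic imine), this cut forms two C–C bonds, the ring and C2' in one catalytic step. The aryl oxygens stay capped, so the new centre cannot re-ionise. The forward reaction needs regiocontrol (diene CH2 to the acrylate β-carbon), one open face of the bound acrylamide and exo approach.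

**Azadiene assembly.** Diene 6 comes from N-acetyl imine 5 by O-silylation. Imine 5 comes from N-silyl aldimine 4 and acetyl chloride 3, and 4 from aldehyde 2, the methoxymethyl ether of 4-hydroxy-2,6-dimethoxybenzaldehyde 1. All three inputs are simple, and the aldehyde is non-enolisable, which the silyl-imine chemistry requires.

## Roads not taken

**Alternative 1: benzannulation of the A ring around a chiral-pool piperidine.** The cut removes C5–C6, C7–C8 and C4a–C5. In the forward step, photolysis of 2-(2-diazoacetyl)-6-phenyl-4H-pyran-4-one A2 triggers a Wolff rearrangement to a vinylketene. [2+2] addition to siloxyalkyne A3 (from L-pipecolic acid A4), four-electron ring opening and six-electron closure then give the flavone A1.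
- Merits: the stereocentre is bought, not made. O5 (free phenol) and O7 (silyl ether) are born differentiated, which is better than the chosen plan's end-game demethylation. The carbamate nitrogen also allows O5 to be methylated without risk of quaternisation.
- Weak points: the ketene must be generated on a photoreactive 4-pyranone whose own C3 has to serve as the terminus of the electrocyclisation. The alkyne carries a branched α-amino carbamate beside the reacting carbon. After the key step, methylation of a chelated and doubly flanked phenol, carbamate removal under acid next to an oxygenated benzylic C–N bond, N-methylation and desilylation are still needed. Both A2 and A3 require multistep preparation.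
- Comparison: the chosen plan sets against the better oxygen differentiation a catalytic key step of a known class and simple inputs.

**Alternative 2: stereoconvergent aza-Michael closure onto an ortho-quinone methide.** The cut is N1'–C2'. A chiral phosphoric acid ionises the racemic benzylic alcohol A6 and the carbamate nitrogen closes the ring 6-exo to give A5.
- Merits: this is the shortest access to the arylpiperidine. It converts a racemate into one enantiomer, and the ortho hydroxyl it needs is a target feature.
- Weak points: the ortho-hydroxybenzyl carbamate in A5 is the very motif that ionises, so the product can re-enter the cation manifold and lose enantiopurity under the catalyst. Carbamate nitrogen is a weak intramolecular nucleophile for this chemistry. A5 has two identical free ortho phenols and a third latent one. Mono-methylation, acylation between the methylated and the para oxygen, and ring closure through the para and not an ortho oxygen are each uncontrolled, so the 8-substituted flavone is a likely contaminant.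
- Comparison: this road is better in step count up to the piperidine. The chosen plan answers with a centre made by C–C bond formation on a fully capped arene and with downstream regiochemistry fixed by symmetry.

**Alternative 3: carbonylative alkyne annulation installs the pyranone last.** The cut removes C4a–C4, C4–C3 and O1–C2. Palladium couples iodophenol A8 with carbon monoxide A10 and phenylacetylene A9 and closes the pyranone to A7, which is identical with 21.
- Merits: convergent and a single step from iodophenol to flavone, through the same ynone logic used here.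
- Weak points: it is an end game only. A8 must still be made enantiopure, by something like the chosen key step. Mono-iodination of a very electron-rich aminophenol, oxidative addition at a di-ortho-substituted iodide beside a free phenol and a tertiary amine, and 5-exo versus 6-endo closure are all open. The 7-O-demethylation remains.
- Comparison: in step count it is no shorter than lithiation/acylation plus cyclisation from 15, since the phenol must first be freed and iodinated. The chosen route uses the directing group already present and needs no transition metal or toxic gas, but the palladium route is a legitimate substitute for steps 10–11.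

Key step: step 4

Assumption: the sense of induction in step 4 is assigned from the square-planar copper(II)–imide chelate model ((S,S)-ligand leaves the Re face of the acrylamide α-carbon open). If the adduct proves antipodal, the (R,R)-ligand is used and nothing else changes.

## Route

Step 1
Reactants: 1 4-hydroxy-2,6-dimethoxybenzaldehyde
Product: 2 2,6-dimethoxy-4-(methoxymethoxy)benzaldehyde
Conditions: MOMCl, K2CO3, acetone, 0 °C→rt
Reagents that add atoms: chloromethyl methyl ether, COCCl
Why: Williamson-type O-alkylation of an acidic para-formyl phenol; the acetal ether survives all basic, reductive and radical steps ahead and later directs the ring metalation.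

Step 2
Reactants: 2 2,6-dimethoxy-4-(methoxymethoxy)benzaldehyde; 3 acetyl chloride
Product: 5 (E)-N-[2,6-dimethoxy-4-(methoxymethoxy)benzylidene]acetamide, via N-trimethylsilyl aldimine 4 (not isolated)
Conditions: LiN(SiMe3)2, THF, 0 °C→rt; Me3SiCl; then 3, 0 °C→rt; evaporate, take up in toluene, filter
Reagents that add atoms: lithium bis(trimethylsilyl)amide, [Li]N([Si](C)(C)C)[Si](C)(C)C
Why: Aza-Peterson condensation of the non-enolisable aldehyde with the silylamide gives the N-silyl aldimine, and N-acylation with loss of chlorosilane gives the N-acyl imine; the push–pull aryl group stabilises it, and it is used crude under exclusion of moisture.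

Step 3
Reactants: 5 (E)-N-[2,6-dimethoxy-4-(methoxymethoxy)benzylidene]acetamide
Product: 6 (E)-N-[2,6-dimethoxy-4-(methoxymethoxy)benzylidene]-1-(tert-butyldimethylsilyloxy)ethenamine
Conditions: TBSOTf (1.05 equiv), Et3N, Et2O, −20 °C→rt; decant from the ammonium salt, concentrate, use at once
Reagents that add atoms: tert-butyldimethylsilyl trifluoromethanesulfonate, CC(C)(C)[Si](C)(C)OS(=O)(=O)C(F)(F)F
Why: Soft enolisation: O-silylation of the amide carbonyl gives an N-acyliminium-type cation that the amine deprotonates at the acetyl methyl group, giving the 3-siloxy-2-azadiene with the conjugated E imine; excess amine and near-stoichiometric triflate protect the acetal ether.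

Step 4
Reactants: 6 (E)-N-[2,6-dimethoxy-4-(methoxymethoxy)benzylidene]-1-(tert-butyldimethylsilyloxy)ethenamine; 7 3-acryloyl-1,3-oxazolidin-2-one
Product: 9 (5S,6S)-6-[2,6-dimethoxy-4-(methoxymethoxy)phenyl]-5-(2-oxo-1,3-oxazolidine-3-carbonyl)piperidin-2-one, via silyl lactim ether cycloadduct 8 (not isolated)
Conditions: Cu(OTf)2/(S,S)-t-Bu-box (10 mol %), 4 Å MS, CH2Cl2, −40 °C→rt; then MeOH, NaHCO3, rt; isolate the trans isomer
Reagents that add atoms: none
Why: This is a copper(II) bis(oxazoline)-catalysed Diels–Alder reaction of a 1-aryl-3-siloxy-2-azadiene with a chelating acryloyl imide, a known reaction class. The square-planar chelate holds 7 s-cis and lowers its LUMO, and the electron-rich diene adds in an asynchronous [4+2] in which the CH2 terminus bonds to the acrylate β-carbon (C4'–C5') ahead of bonding between the imine carbon and the α-carbon (C2'–C3'). The six-membered ring is closed by the cycloaddition itself, suprafacial on both partners, and methanolysis of the O-silyl lactim 8 releases the lactam. C3' is set by the ligand, whose tert-butyl group blocks one face of the bound acrylamide so that the diene adds to the Re face of the α-carbon. C2' follows from the E geometry of the imine and exo approach, with the diene backbone turned away from the imide chelate, which together give the trans (2'S,3'S) adduct. Regiochemistry is secured by the matched polarisation of the ketene N,O-acetal terminus and the Michael position. Exo and endo adducts formed on the same acrylamide face have opposite configuration at C2', so the trans isomer must be freed of any cis isomer here, before C3' is erased. The siloxy group and three ring oxygens make the diene electron-rich enough to offset the hindrance of the di-ortho-substituted aryl group.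

Step 5
Reactants: 9 (5S,6S)-6-[2,6-dimethoxy-4-(methoxymethoxy)phenyl]-5-(2-oxo-1,3-oxazolidine-3-carbonyl)piperidin-2-one
Product: 11 (2S,3S)-2-[2,6-dimethoxy-4-(methoxymethoxy)phenyl]-6-oxopiperidine-3-carboxylic acid, via peroxy acid 10 (not isolated)
Conditions: LiOH, 30 % H2O2, THF–H2O, 0 °C; aq. Na2SO3; cold HCl to pH 3
Reagents that add atoms: hydrogen peroxide, OO
Why: Hydroperoxide cleaves the exocyclic imide carbonyl selectively and sulfite reduces the peroxy acid; the lactam is untouched, C2' has no acidic hydrogen, and epimerisation at C3' would be harmless.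

Step 6
Reactants: 11 (2S,3S)-2-[2,6-dimethoxy-4-(methoxymethoxy)phenyl]-6-oxopiperidine-3-carboxylic acid
Product: 13 (6S)-6-[2,6-dimethoxy-4-(methoxymethoxy)phenyl]piperidin-2-one, via thiohydroxamate ester 12 (not isolated)
Conditions: N-hydroxypyridine-2-thione, DCC, DMAP (cat.), CH2Cl2, rt, dark; then t-BuSH, hν (tungsten lamp), rt
Reagents that add atoms: none
Why: Barton reductive decarboxylation: the thiohydroxamate ester fragments in a radical chain to a secondary C3' radical that abstracts hydrogen from the thiol; the C3' centre disappears and C2', not part of the radical, keeps its configuration.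

Step 7
Reactants: 13 (6S)-6-[2,6-dimethoxy-4-(methoxymethoxy)phenyl]piperidin-2-one
Product: 14 (6S)-6-[2,6-dimethoxy-4-(methoxymethoxy)phenyl]-1-methylpiperidin-2-one
Conditions: NaH, MeI, THF–DMF, 0 °C→rt
Reagents that add atoms: iodomethane, CI
Why: N-alkylation of the lactam anion; mono-methylation is guaranteed at the amide stage and the base is too weak to touch the lactam α-carbon or C2'–H.

Step 8
Reactants: 14 (6S)-6-[2,6-dimethoxy-4-(methoxymethoxy)phenyl]-1-methylpiperidin-2-one
Product: 15 (2S)-2-[2,6-dimethoxy-4-(methoxymethoxy)phenyl]-1-methylpiperidine
Conditions: LiAlH4, THF, reflux; H2O/NaOH work-up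
Reagents that add atoms: none
Why: Hydride reduction of a tertiary lactam to the amine; aryl ethers and the acetal are inert and the stereocentre is not involved.

Step 9
Reactants: 16 3-phenylpropiolic acid
Product: 17 N-methoxy-N-methyl-3-phenylpropiolamide
Conditions: MeNH(OMe)·HCl, EDC·HCl, N-methylmorpholine, CH2Cl2, 0 °C→rt
Reagents that add atoms: N,O-dimethylhydroxylamine hydrochloride, CNOC.Cl
Why: Carbodiimide amide coupling at low temperature, which keeps the hydroxylamine from adding to the alkyne.

Step 10
Reactants: 15 (2S)-2-[2,6-dimethoxy-4-(methoxymethoxy)phenyl]-1-methylpiperidine; 17 N-methoxy-N-methyl-3-phenylpropiolamide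
Product: 19 1-{2,4-dimethoxy-6-(methoxymethoxy)-3-[(2S)-1-methylpiperidin-2-yl]phenyl}-3-phenylprop-2-yn-1-one, via aryllithium 18 (not isolated)
Conditions: n-BuLi, TMEDA, THF, 0 °C; then 17, −78→−20 °C; inverse quench into cold 1 M HCl, then NaHCO3
Reagents that add atoms: none
Why: Directed ortho-metalation: the methoxymethoxy and methoxy groups cooperatively direct lithiation to the ring C–H between them (the two such positions are equivalent by rotation about the aryl–C2' bond), and the aryllithium adds once to the Weinreb amide through a chelated tetrahedral adduct that releases the ynone only on quench. The cold acidic quench protonates the liberated hydroxylamine before it can add to the ynone.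

Step 11
Reactants: 19 1-{2,4-dimethoxy-6-(methoxymethoxy)-3-[(2S)-1-methylpiperidin-2-yl]phenyl}-3-phenylprop-2-yn-1-one
Product: 21 5,7-dimethoxy-6-[(2S)-1-methylpiperidin-2-yl]-2-phenyl-4H-chromen-4-one, via ortho-hydroxyaryl ynone 20 (not isolated)
Conditions: HCl (3 M in MeOH), 50 °C; then aq. NaHCO3
Reagents that add atoms: none
Why: Acidic methanolysis of the acetal frees the phenol, which closes onto the β-carbon of the protonated ynone in a 6-endo oxa-Michael cyclisation, directly or by addition–elimination through the β-methoxy enone; both paths end in the pyranone. The ring is now acyl-deactivated and the amine protonated, which disfavours ionisation at C2'.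

Step 12
Reactants: 21 5,7-dimethoxy-6-[(2S)-1-methylpiperidin-2-yl]-2-phenyl-4H-chromen-4-one
Product: 22 7-hydroxy-5-methoxy-6-[(2S)-1-methylpiperidin-2-yl]-2-phenyl-4H-chromen-4-one
Conditions: NaSEt (2–3 equiv), DMF, 100 °C; dilute HCl to pH 7
Reagents that add atoms: none
Why: Nucleophilic (SN2) O-demethylation by thiolate goes to the ether whose phenoxide is the better leaving group: O7 is para to the C4 carbonyl, whereas a 5-phenoxide would be destabilised by the peri carbonyl oxygen. The phenoxide formed first deactivates the ring towards a second cleavage, and basic aprotic conditions offer no leaving group at C2'.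

## Compound list

1 | 4-hydroxy-2,6-dimethoxybenzaldehyde | COc1cc(O)cc(OC)c1C=O | starting material
2 | 2,6-dimethoxy-4-(methoxymethoxy)benzaldehyde | COCOc1cc(OC)c(C=O)c(OC)c1 | intermediate
3 | acetyl chloride | CC(=O)Cl | starting material
4 | (E)-1-[2,6-dimethoxy-4-(methoxymethoxy)phenyl]-N-(trimethylsilyl)methanimine (not isolated) | C[Si](C)(C)/N=C/c1c(OC)cc(OCOC)cc1OC | intermediate
5 | (E)-N-[2,6-dimethoxy-4-(methoxymethoxy)benzylidene]acetamide | CC(=O)/N=C/c1c(OC)cc(OCOC)cc1OC | intermediate
6 | (E)-N-[2,6-dimethoxy-4-(methoxymethoxy)benzylidene]-1-(tert-butyldimethylsilyloxy)ethenamine | C=C(O[Si](C)(C)C(C)(C)C)/N=C/c1c(OC)cc(OCOC)cc1OC | intermediate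
7 | 3-acryloyl-1,3-oxazolidin-2-one | C=CC(=O)N1CCOC1=O | starting material
8 | 3-{[(2S,3S)-6-(tert-butyldimethylsilyloxy)-2-[2,6-dimethoxy-4-(methoxymethoxy)phenyl]-2,3,4,5-tetrahydropyridin-3-yl]carbonyl}-1,3-oxazolidin-2-one (not isolated) | CC(C)(C)[Si](C)(C)OC1=N[C@@H]([C@H](CC1)C(=O)N1CCOC1=O)c1c(OC)cc(OCOC)cc1OC | intermediate
9 | (5S,6S)-6-[2,6-dimethoxy-4-(methoxymethoxy)phenyl]-5-(2-oxo-1,3-oxazolidine-3-carbonyl)piperidin-2-one (trans) | O=C1CC[C@H](C(=O)N2CCOC2=O)[C@H](N1)c1c(OC)cc(OCOC)cc1OC | intermediate
10 | (2S,3S)-2-[2,6-dimethoxy-4-(methoxymethoxy)phenyl]-6-oxopiperidine-3-carboperoxoic acid (not isolated) | O=C1CC[C@H](C(=O)OO)[C@H](N1)c1c(OC)cc(OCOC)cc1OC | intermediate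
11 | (2S,3S)-2-[2,6-dimethoxy-4-(methoxymethoxy)phenyl]-6-oxopiperidine-3-carboxylic acid | O=C1CC[C@H](C(=O)O)[C@H](N1)c1c(OC)cc(OCOC)cc1OC | intermediate
12 | 2-thioxopyridin-1(2H)-yl (2S,3S)-2-[2,6-dimethoxy-4-(methoxymethoxy)phenyl]-6-oxopiperidine-3-carboxylate (not isolated) | O=C1CC[C@H](C(=O)ON2C=CC=CC2=S)[C@H](N1)c1c(OC)cc(OCOC)cc1OC | intermediate
13 | (6S)-6-[2,6-dimethoxy-4-(methoxymethoxy)phenyl]piperidin-2-one | O=C1CCC[C@H](N1)c1c(OC)cc(OCOC)cc1OC | intermediate
14 | (6S)-6-[2,6-dimethoxy-4-(methoxymethoxy)phenyl]-1-methylpiperidin-2-one | O=C1CCC[C@H](N1C)c1c(OC)cc(OCOC)cc1OC | intermediate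
15 | (2S)-2-[2,6-dimethoxy-4-(methoxymethoxy)phenyl]-1-methylpiperidine | CN1CCCC[C@H]1c1c(OC)cc(OCOC)cc1OC | intermediate
16 | 3-phenylpropiolic acid | OC(=O)C#Cc1ccccc1 | starting material
17 | N-methoxy-N-methyl-3-phenylpropiolamide | CON(C)C(=O)C#Cc1ccccc1 | intermediate
18 | {2,4-dimethoxy-6-(methoxymethoxy)-3-[(2S)-1-methylpiperidin-2-yl]phenyl}lithium (not isolated) | [Li]c1c(OC)c([C@@H]2CCCCN2C)c(OC)cc1OCOC | intermediate
19 | 1-{2,4-dimethoxy-6-(methoxymethoxy)-3-[(2S)-1-methylpiperidin-2-yl]phenyl}-3-phenylprop-2-yn-1-one | O=C(C#Cc1ccccc1)c1c(OC)c([C@@H]2CCCCN2C)c(OC)cc1OCOC | intermediate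
20 | 1-{6-hydroxy-2,4-dimethoxy-3-[(2S)-1-methylpiperidin-2-yl]phenyl}-3-phenylprop-2-yn-1-one (not isolated) | O=C(C#Cc1ccccc1)c1c(OC)c([C@@H]2CCCCN2C)c(OC)cc1O | intermediate
21 | 5,7-dimethoxy-6-[(2S)-1-methylpiperidin-2-yl]-2-phenyl-4H-chromen-4-one | COc1c([C@@H]2CCCCN2C)c(OC)cc2oc(-c3ccccc3)cc(=O)c12 | intermediate
22 | 7-hydroxy-5-methoxy-6-[(2S)-1-methylpiperidin-2-yl]-2-phenyl-4H-chromen-4-one | COc1c([C@@H]2CCCCN2C)c(O)cc2oc(-c3ccccc3)cc(=O)c12 | target

## Step count and least certain steps

Total: 12 steps. Longest linear sequence: 11 steps (steps 1–8 and 10–12, from 1); step 9 is a one-step side branch.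

**Step 4 (key step).**
- Most likely failure: slow or stalled cycloaddition. The twisted di-ortho-methoxyaryl group shields the imine terminus, and the Lewis-basic diene (nitrogen plus ortho methoxy) can sequester copper.
- Second failure: erosion of exo selectivity. Exo and endo adducts carry opposite C2' configuration, so after decarboxylation this becomes loss of enantiopurity.
- Third failure: hydrolytic loss of the diene.
- Fallback (auxiliary control with physical separation): diene 6 is combined with (R)-3-acryloyl-4-benzyl-1,3-oxazolidin-2-one F1 under a stoichiometric chelating Lewis acid (Et2AlCl or MgBr2·OEt2, CH2Cl2, low temperature). This gives, by way of the silyl lactim ether cycloadduct F2 and methanolysis, the auxiliary-bearing trans lactam F3. All stereoisomeric adducts are now diastereomers and can be separated and assigned before the auxiliary is removed. LiOH/H2O2 cleavage of F3 returns to the route at acid 11.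

**Step 12.**
- Most likely failure: incomplete discrimination between the two methyl ethers (competing cleavage at O5 or double cleavage), since both flank the bulky C6 substituent.
- Second failure: thiolate addition to the pyranone at high temperature.
- Fallback (protecting-group differentiation in place of kinetic selectivity): flavone 21 is demethylated exhaustively with excess thiolate at higher temperature to 5,7-dihydroxy-6-[(2S)-1-methylpiperidin-2-yl]flavone F8. The non-chelated, more acidic 7-hydroxyl is silylated (TIPSCl, imidazole, DMF) to the 7-O-triisopropylsilyl ether F9. The chelated 5-hydroxyl is methylated under Mitsunobu conditions (MeOH, PPh3, DIAD), which avoids a free alkylating agent at the tertiary amine, to the 5-methoxy-7-silyloxy flavone F10. Fluoride (TBAF, THF) then returns to the route at target 22.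

**Step 10.**
- Most likely failure: competing deprotonation at the benzylic C2'–H, with loss of configuration, or incomplete ring metalation.
- Second failure: conjugate addition of the aryllithium, or of the liberated hydroxylamine, to the alkynyl carbonyl system.
- Fallback (electrophilic in place of anionic acylation): amine 15 is deprotected (HCl, MeOH, rt) to (S)-3,5-dimethoxy-4-(1-methylpiperidin-2-yl)phenol F4. Friedel–Crafts acetylation ortho to the hydroxyl (AcOH, BF3·OEt2, moderate temperature) gives the 2-hydroxyacetophenone F5. Benzoyl chloride with excess LiHMDS in THF gives the 1,3-diketone F6 through the Baker–Venkataraman acyl transfer. Cyclodehydration (cat. H2SO4, AcOH) returns to the route at flavone 21. This sequence is held in reserve because it exposes a free electron-rich phenol and the benzylic amine to a warm Lewis acid.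

**Step 11.**
- Most likely failure: 5-exo closure (aurone-type ring) competing with 6-endo closure, or stalling at an open-chain β-alkoxy or β-chloro enone.
- Fallback (addition–elimination in place of alkyne hydroalkoxylation): ynone 19 is treated with diethylamine (EtOH, rt) to give the (E)-β-(diethylamino) enone F7, in which the β-carbon is the only electrophilic site. Acidic methanol then removes the acetal, and the phenol displaces the amine with six-ring closure only, returning to the route at flavone 21.

## Further compounds

F1 | step 4 | (4R)-3-acryloyl-4-benzyl-1,3-oxazolidin-2-one | C=CC(=O)N1[C@H](Cc2ccccc2)COC1=O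
F2 | step 4 | (4R)-4-benzyl-3-{[(2S,3S)-6-(tert-butyldimethylsilyloxy)-2-[2,6-dimethoxy-4-(methoxymethoxy)phenyl]-2,3,4,5-tetrahydropyridin-3-yl]carbonyl}-1,3-oxazolidin-2-one | CC(C)(C)[Si](C)(C)OC1=N[C@@H]([C@H](CC1)C(=O)N1[C@H](Cc2ccccc2)COC1=O)c1c(OC)cc(OCOC)cc1OC
F3 | step 4 | (4R)-4-benzyl-3-{[(2S,3S)-2-[2,6-dimethoxy-4-(methoxymethoxy)phenyl]-6-oxopiperidin-3-yl]carbonyl}-1,3-oxazolidin-2-one | O=C1CC[C@H](C(=O)N2[C@H](Cc3ccccc3)COC2=O)[C@H](N1)c1c(OC)cc(OCOC)cc1OC
F4 | step 10 | 3,5-dimethoxy-4-[(2S)-1-methylpiperidin-2-yl]phenol | Oc1cc(OC)c([C@@H]2CCCCN2C)c(OC)c1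
F5 | step 10 | 1-{6-hydroxy-2,4-dimethoxy-3-[(2S)-1-methylpiperidin-2-yl]phenyl}ethan-1-one | CC(=O)c1c(O)cc(OC)c([C@@H]2CCCCN2C)c1OC
F6 | step 10 | 1-{6-hydroxy-2,4-dimethoxy-3-[(2S)-1-methylpiperidin-2-yl]phenyl}-3-phenylpropane-1,3-dione | O=C(CC(=O)c1ccccc1)c1c(O)cc(OC)c([C@@H]2CCCCN2C)c1OC
F7 | step 11 | (E)-3-(diethylamino)-1-{2,4-dimethoxy-6-(methoxymethoxy)-3-[(2S)-1-methylpiperidin-2-yl]phenyl}-3-phenylprop-2-en-1-one | CCN(CC)/C(=C/C(=O)c1c(OC)c([C@@H]2CCCCN2C)c(OC)cc1OCOC)c1ccccc1
F8 | step 12 | 5,7-dihydroxy-6-[(2S)-1-methylpiperidin-2-yl]-2-phenyl-4H-chromen-4-one | Oc1c([C@@H]2CCCCN2C)c(O)cc2oc(-c3ccccc3)cc(=O)c12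
F9 | step 12 | 5-hydroxy-6-[(2S)-1-methylpiperidin-2-yl]-2-phenyl-7-(triisopropylsilyloxy)-4H-chromen-4-one | Oc1c([C@@H]2CCCCN2C)c(O[Si](C(C)C)(C(C)C)C(C)C)cc2oc(-c3ccccc3)cc(=O)c12
F10 | step 12 | 5-methoxy-6-[(2S)-1-methylpiperidin-2-yl]-2-phenyl-7-(triisopropylsilyloxy)-4H-chromen-4-one | COc1c([C@@H]2CCCCN2C)c(O[Si](C(C)C)(C(C)C)C(C)C)cc2oc(-c3ccccc3)cc(=O)c12
A1 | alternative 1 | tert-butyl (2S)-2-[5-hydroxy-4-oxo-2-phenyl-7-(triisopropylsilyloxy)-4H-chromen-6-yl]piperidine-1-carboxylate | Oc1c([C@@H]2CCCCN2C(=O)OC(C)(C)C)c(O[Si](C(C)C)(C(C)C)C(C)C)cc2oc(-c3ccccc3)cc(=O)c12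
A2 | alternative 1 | 2-(2-diazoacetyl)-6-phenyl-4H-pyran-4-one | [N-]=[N+]=CC(=O)c1cc(=O)cc(-c2ccccc2)o1
A3 | alternative 1 | tert-butyl (2S)-2-[(triisopropylsilyloxy)ethynyl]piperidine-1-carboxylate | CC(C)(C)OC(=O)N1CCCC[C@H]1C#CO[Si](C(C)C)(C(C)C)C(C)C
A4 | alternative 1 | L-pipecolic acid, (2S)-piperidine-2-carboxylic acid | OC(=O)[C@@H]1CCCCN1
A5 | alternative 2 | benzyl (2S)-2-[4-(benzyloxy)-2,6-dihydroxyphenyl]piperidine-1-carboxylate | Oc1cc(OCc2ccccc2)cc(O)c1[C@@H]1CCCCN1C(=O)OCc1ccccc1
A6 | alternative 2 | benzyl N-{5-[4-(benzyloxy)-2,6-dihydroxyphenyl]-5-hydroxypentyl}carbamate (racemic) | OC(CCCCNC(=O)OCc1ccccc1)c1c(O)cc(OCc2ccccc2)cc1O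
A7 | alternative 3 | 5,7-dimethoxy-6-[(2S)-1-methylpiperidin-2-yl]-2-phenyl-4H-chromen-4-one (identical with 21) | COc1c([C@@H]2CCCCN2C)c(OC)cc2oc(-c3ccccc3)cc(=O)c12
A8 | alternative 3 | 2-iodo-3,5-dimethoxy-4-[(2S)-1-methylpiperidin-2-yl]phenol | Oc1cc(OC)c([C@@H]2CCCCN2C)c(OC)c1I
A9 | alternative 3 | phenylacetylene | C#Cc1ccccc1
A10 | alternative 3 | carbon monoxide | [C-]#[O+]
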